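**Remark (numbering):** the eastern bicycle is numbered as a perhydro-1-benzoxepine (O1, C2, C3, C4, C5, C5a, C6–C9, C9a) and the western bicycle as a hydroazulene (C1–C3, C3a, C4–C8, C8a). The target is read as the (3R,5aR,6R,7S,9aR)-benzoxepane joined through CH2CH2 to C5 of a (3aR,5R,6S,8aR)-hydroazulene.

## Retrosynthetic overview

1. The C6-methyl carbinol of the hydroazulene is cut back to a ketone (MeLi/CeCl3), and the CH2–CH2 linker to a Giese addition of oxepane iodide 15 to α-methylene ketone 34.
2. Enabling feature: in the oxepane ring, atoms C9a–O1–C2(CH3)2–C3(O)–C4 are the five ring atoms of a 2,2-dimethylfuran-3(2H)-one that lacks only its C4–C9a bond, and C5–C5a is a two-carbon unit lying between them. The oxepane is therefore a furanone into whose C=C bond an isopropenyl C=C has been inserted.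
3. Key step: intramolecular [2+2] photocycloaddition of furanone 10 forms C4–C5 and C5a–C9a at once, closing the cyclohexane and a cyclobutane. Strain-releasing SmI2 cleavage of the cyclobutane bond C4–C9a then gives the oxepanone. The precursor comes from nerol (Sharpless epoxidation, isopropenyl–copper opening).
4. The hydroazulenone comes from (S)-carvone: ring contraction to a cyclopentene (epoxide cleavage/aldol), reductive allylic transposition to set the cis ring fusion, ring-closing metathesis, then Me2CuLi/Mannich methylenation.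
5. Ring order: east — cyclohexane and cyclobutane (step 8), then oxepane (step 9); west — cyclopentene (step 17), then cycloheptenone (step 24).

Key step: step 8

## Route

**Eastern fragment (steps 1–12)**

Step 1
Reactants: 1 nerol
Product: 2 (2R,3S)-2,3-epoxynerol
Conditions: Ti(OiPr)4 (cat.), D-(−)-diethyl tartrate (cat.), t-BuOOH, 4 Å molecular sieves, CH2Cl2, −20 °C
Reagents that add atoms: tert-butyl hydroperoxide, CC(C)(C)OO
Why: Sharpless asymmetric epoxidation; the allylic hydroxyl restricts oxidation to the 2,3-alkene and the D-tartrate selects the face that gives the (2R,3S)-epoxide, which fixes the future C7 carbinol.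

Step 2
Reactants: 2 (2R,3S)-2,3-epoxynerol
Product: 3 (2S,3S)-3,7-dimethyl-2-(prop-1-en-2-yl)oct-6-ene-1,3-diol
Conditions: CH2=C(CH3)MgBr (excess), CuI (cat.), THF, −30 to 0 °C
Reagents that add atoms: isopropenylmagnesium bromide, CC(=C)[Mg]Br
Why: Copper-catalysed SN2 opening of a 2,3-epoxy alcohol; attack at the less substituted C2 with inversion converts the cis-epoxide into the required relative configuration of the future C6 and C7.

Step 3
Reactants: 3 the diol
Product: 4 (4S,5S)-2,2-di-tert-butyl-4-methyl-4-(4-methylpent-3-en-1-yl)-5-(prop-1-en-2-yl)-1,3,2-dioxasilinane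
Conditions: tBu2Si(OTf)2, 2,6-lutidine, CH2Cl2, 0 °C to rt
Reagents that add atoms: di-tert-butylsilyl bis(trifluoromethanesulfonate), CC(C)(C)[Si](OS(=O)(=O)C(F)(F)F)(OS(=O)(=O)C(F)(F)F)C(C)(C)C
Why: Silylene acetal formation of a 1,3-diol; it masks both hydroxyls (the tertiary one could otherwise add to the furanone) and holds the two future reacting arms cis on a six-membered ring.

Step 4
Reactants: 4 the silylene acetal
Product: 6 3-[(4S,5S)-2,2-di-tert-butyl-4-methyl-5-(prop-1-en-2-yl)-1,3,2-dioxasilinan-4-yl]propanal, via epoxide 5 (not isolated)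
Conditions: mCPBA (1.0 equiv), NaHCO3, CH2Cl2, 0 °C; then H5IO6, THF/H2O, 0 °C
Reagents that add atoms: 3-chloroperoxybenzoic acid, OOC(=O)c1cccc(Cl)c1
Why: Prilezhaev epoxidation should select the electron-rich trisubstituted alkene over the hindered 1,1-disubstituted isopropenyl group, and periodic acid cleavage of the epoxide gives the aldehyde and acetone without touching a stereocentre.

Step 5
Reactants: 6 the aldehyde
Product: 7 7-[(4S,5S)-2,2-di-tert-butyl-4-methyl-5-(prop-1-en-2-yl)-1,3,2-dioxasilinan-4-yl]-2-methylhept-3-yne-2,5-diol (C5 epimers)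
Conditions: 2-methylbut-3-yn-2-ol, n-BuLi (2 equiv), THF, −78 °C; then 6, −78 to 0 °C
Reagents that add atoms: 2-methylbut-3-yn-2-ol, CC(C)(O)C#C
Why: 1,2-Addition of a lithium acetylide to an aldehyde; the new carbinol centre is oxidised in step 6, so its configuration is irrelevant.

Step 6
Reactants: 7 the propargylic diol
Product: 8 1-[(4S,5S)-2,2-di-tert-butyl-4-methyl-5-(prop-1-en-2-yl)-1,3,2-dioxasilinan-4-yl]-6-hydroxy-6-methylhept-4-yn-3-one
Conditions: MnO2 (activated, excess), CH2Cl2, rt
Reagents that add atoms: none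
Why: MnO2 oxidation of the secondary propargylic alcohol; the tertiary propargylic hydroxyl cannot be oxidised.

Step 7
Reactants: 8 the ynone
Product: 10 5-{2-[(4S,5S)-2,2-di-tert-butyl-4-methyl-5-(prop-1-en-2-yl)-1,3,2-dioxasilinan-4-yl]ethyl}-2,2-dimethylfuran-3(2H)-one, via enaminone 9 (not isolated)
Conditions: Et2NH, EtOH, rt; then aq. AcOH, rt
Reagents that add atoms: none
Why: Conjugate addition of the amine to the ynone, then acid hydrolysis, attack of the tertiary hydroxyl on the distal ketone and dehydration: the standard 3(2H)-furanone synthesis from γ-hydroxy ynones.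

Step 8
Reactants: 10 the furanone
Product: 11 cyclobutane photoadduct (2,2-dimethyl-3-oxooxolane, cyclobutane, cyclohexane and dioxasilinane rings; both cyclobutane fusions cis; quaternary methyl anti to H-6)
Conditions: hν (350 nm, uranium-glass filter), degassed MeCN (0.005 M), rt
Reagents that add atoms: none
Why: Excitation of the 3(2H)-furanone (a cyclic β-alkoxy enone) gives its triplet, whose β-carbon C5 (future C9a) bonds to the internal alkene carbon (future C5a) to give a chair-like six-membered 1,4-biradical that collapses by bonding furanone C4 (future C4) to the terminal CH2 (future C5); this is an intramolecular enone–alkene [2+2] photocycloaddition of the de Mayo type in the straight mode. The cyclohexane closes by 6-exo attack of the enone β-carbon on the proximal alkene carbon, the cyclobutane by recombination of the 1,4-biradical, and both new ring fusions (cyclobutane/cyclohexane and cyclobutane/oxolanone) are cis by necessity. C5a is controlled by the resident C6 centre: in the chair that keeps the C6–CH2O bond equatorial and the allylic C6–H eclipsed with the C=CH2 bond, the methyl group becomes axial and anti to H-6, while C9a and the transient C4 centre follow from the cis fusions. The step needs straight over crossed regiochemistry, which the four-atom tether and the preference of the β-carbon for the proximal, more substituted alkene carbon secure, and it needs one alkene face, which the cis disposition of the two arms on the dioxasilinane and the allylic conformational bias secure. The cyclobutane so formed carries the strain that is released in step 9.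

Step 9
Reactants: 11 the photoadduct
Product: 12 di-tert-butylsilylene acetal of (5aR,6S,7S,9aR)-7-hydroxy-6-(hydroxymethyl)-2,2,5a,7-tetramethyloctahydro-1-benzoxepin-3(2H)-one (trans-fused)
Conditions: SmI2 (2.5 equiv), HMPA, THF, −78 to 0 °C; aq. NH4Cl
Reagents that add atoms: none
Why: SmI2 ketyl formation at C3 and β-scission of the cyclobutyl ketone (strain release) cleave C4–C9a, the only bond whose cleavage gives a tertiary α-alkoxy radical and a samarium enolate; hydrogen transfer to C9a anti to the axial C5a methyl should give the trans-fused oxepanone.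

Step 10
Reactants: 12 the oxepanone
Product: 13 di-tert-butylsilylene acetal (6-CH2O/7-O) of (3R,5aR,6S,7S,9aR)-6-(hydroxymethyl)-2,2,5a,7-tetramethyldecahydro-1-benzoxepine-3,7-diol
Conditions: (S)-2-methyl-CBS-oxazaborolidine (cat.), BH3·SMe2, THF, −20 °C
Reagents that add atoms: none
Why: Corey–Bakshi–Shibata reduction; the catalyst distinguishes the quaternary C2 from the C4 methylene and should give the (3R)-alcohol under reagent control.

Step 11
Reactants: 13 the protected oxepanol
Product: 14 (3R,5aR,6S,7S,9aR)-6-(hydroxymethyl)-2,2,5a,7-tetramethyldecahydro-1-benzoxepine-3,7-diol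
Conditions: HF·pyridine, pyridine, THF, 0 °C to rt
Reagents that add atoms: none
Why: Fluoride cleavage of the silylene acetal; the ether, secondary and tertiary alcohols are inert.

Step 12
Reactants: 14 the triol
Product: 15 (3R,5aR,6R,7S,9aR)-6-(iodomethyl)-2,2,5a,7-tetramethyldecahydro-1-benzoxepine-3,7-diol
Conditions: I2, PPh3, imidazole, THF, 0 °C to rt
Reagents that add atoms: iodine, II
Why: Appel-type iodination; only the primary hydroxyl reacts, since the C3 alcohol is neopentylic and the C7 alcohol tertiary.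

**Western fragment (steps 13–26)**

Step 13
Reactants: 16 (S)-(+)-carvone
Product: 17 (1S,5S)-cis-carveol
Conditions: NaBH4, CeCl3·7H2O, MeOH, −78 to 0 °C
Reagents that add atoms: none
Why: Luche 1,2-reduction; axial hydride delivery gives the alcohol cis to the isopropenyl group.

Step 14
Reactants: 17 cis-carveol
Product: 18 (1S,2S,4R,6R)-1-methyl-4-(prop-1-en-2-yl)-7-oxabicyclo[4.1.0]heptan-2-ol
Conditions: VO(acac)2 (cat.), t-BuOOH, toluene, 0 °C to rt
Reagents that add atoms: tert-butyl hydroperoxide, CC(C)(C)OO
Why: Hydroxyl-directed vanadium-catalysed epoxidation; oxygen is delivered syn to the hydroxyl and only to the allylic alkene, leaving the isopropenyl group intact.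

Step 15
Reactants: 18 the epoxy alcohol
Product: 19 tert-butyldimethylsilyl ether of 18 (configuration unchanged)
Conditions: TBSCl, imidazole, DMF, rt
Reagents that add atoms: tert-butyldimethylsilyl chloride, CC(C)(C)[Si](C)(C)Cl
Why: Silylation; it prevents α-ketol cleavage and lactol formation in steps 16–17 and keeps the carbinol configuration for step 22.

Step 16
Reactants: 19 the silyl ether
Product: 20 (3R,5S)-5-[(tert-butyldimethylsilyl)oxy]-6-oxo-3-(prop-1-en-2-yl)heptanal
Conditions: H5IO6, THF/Et2O, 0 °C
Reagents that add atoms: orthoperiodic acid (supplies the ketone oxygen), OI(O)(O)(O)(O)=O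
Why: Periodic acid cleavage of the trisubstituted epoxide to a keto aldehyde; both stereocentres are untouched.

Step 17
Reactants: 20 the keto aldehyde
Product: 21 (3S,5S)-3-[(tert-butyldimethylsilyl)oxy]-2-methyl-5-(prop-1-en-2-yl)cyclopent-1-ene-1-carbaldehyde
Conditions: piperidine (cat.), AcOH (cat.), benzene, rt
Reagents that add atoms: none
Why: Amine-catalysed intramolecular aldol condensation (aldehyde enamine onto the methyl ketone) contracts the ring to the cyclopentene carbaldehyde; the silyloxy and isopropenyl groups stay cis.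

Step 18
Reactants: 21 the enal
Product: 22 [(3S,5S)-3-[(tert-butyldimethylsilyl)oxy]-2-methyl-5-(prop-1-en-2-yl)cyclopent-1-en-1-yl]methanol
Conditions: NaBH4, CeCl3·7H2O, MeOH, 0 °C
Reagents that add atoms: none
Why: Luche 1,2-reduction of the enal to the primary allylic alcohol.

Step 19
Reactants: 22 the allylic alcohol
Product: 23 allylic bromide corresponding to 22 (CH2Br in place of CH2OH)
Conditions: CBr4, PPh3, CH2Cl2, 0 °C
Reagents that add atoms: carbon tetrabromide, BrC(Br)(Br)Br
Why: Appel bromination of a primary allylic alcohol; SN2 at the unhindered CH2 is preferred over SN2′ at the fully substituted alkene carbon.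

Step 20
Reactants: 23 the allylic bromide
Product: 24 3-[(3S,5S)-3-[(tert-butyldimethylsilyl)oxy]-2-methyl-5-(prop-1-en-2-yl)cyclopent-1-en-1-yl]-N-methoxy-N-methylpropanamide
Conditions: N-methoxy-N-methylacetamide, LiN(iPr)2, THF, −78 °C; then 23, −78 to −20 °C
Reagents that add atoms: N-methoxy-N-methylacetamide, CC(=O)N(C)OC
Why: SN2 alkylation of an amide enolate by a primary allylic bromide installs the two missing ring carbons (future C7 and C6) at the correct oxidation level.

Step 21
Reactants: 24 the silyl ether amide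
Product: 25 3-[(3S,5S)-3-hydroxy-2-methyl-5-(prop-1-en-2-yl)cyclopent-1-en-1-yl]-N-methoxy-N-methylpropanamide
Conditions: Bu4NF, THF, 0 °C to rt
Reagents that add atoms: none
Why: Fluoride desilylation liberates the allylic alcohol (cis to the isopropenyl group).

Step 22
Reactants: 25 the allylic alcohol
Product: 28 N-methoxy-N-methyl-3-[(1R,5R)-2-methyl-5-(prop-1-en-2-yl)cyclopent-2-en-1-yl]propanamide, via hydrazine adduct 26 (not isolated), via allylic diazene 27 (not isolated)
Conditions: 2-nitrobenzenesulfonylhydrazide, PPh3, diethyl azodicarboxylate, N-methylmorpholine, −30 °C, then rt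
Reagents that add atoms: none
Why: Mitsunobu displacement with the sulfonylhydrazide inverts the carbinol, loss of sulfinic acid gives the monoalkyl diazene, and its retro-ene loss of N2 delivers hydrogen suprafacially to the ring carbon that bears the chain, on the face anti to the isopropenyl group; this reductive 1,3-transposition places the alkene at C1=C2 and sets the cis relationship of the future H-3a and H-8a.

Step 23
Reactants: 28 the transposed amide
Product: 29 5-[(1R,5R)-2-methyl-5-(prop-1-en-2-yl)cyclopent-2-en-1-yl]pent-1-en-3-one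
Conditions: CH2=CHMgBr, THF, −78 to 0 °C; cold aq. NH4Cl
Reagents that add atoms: vinylmagnesium bromide, C=C[Mg]Br
Why: Weinreb ketone synthesis; the chelated tetrahedral intermediate prevents over-addition and releases the vinyl ketone on work-up.

Step 24
Reactants: 29 the vinyl ketone
Product: 30 (3aR,8aR)-1,4-dimethyl-3,3a,8,8a-tetrahydroazulen-6(7H)-one
Conditions: second-generation Grubbs catalyst (H2IMes)(PCy3)Cl2Ru=CHPh (cat.), CH2Cl2 (0.005 M), 40 °C
Reagents that add atoms: none
Why: Ring-closing metathesis of the enone with the isopropenyl group closes the seven-membered ring as a β-methyl enone; the trisubstituted ring alkene is inert and the cis fusion is already fixed.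

Step 25
Reactants: 30 the dienone
Product: 32 (3aR,8aR)-5-[(dimethylamino)methyl]-1,4,4-trimethyl-3,3a,4,5,8,8a-hexahydroazulen-6(7H)-one (C5 epimers), via silyl enol ether 31 (not isolated)
Conditions: Me2CuLi (from MeLi and CuI), Me3SiCl, THF/Et2O, −78 to −20 °C; then CH2=NMe2+ I−, CH2Cl2, rt
Reagents that add atoms: lithium dimethylcuprate, [Li+].C[Cu-]C; Eschenmoser's salt, C=[N+](C)C.[I-]
Why: Cuprate conjugate addition creates the gem-dimethyl carbon C4 (no stereocentre) and gives the enol ether regiospecifically toward C5, which undergoes a Mannich reaction with the iminium salt.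

Step 26
Reactants: 32 the Mannich base
Product: 34 (3aR,8aR)-1,4,4-trimethyl-5-methylidene-3,3a,4,5,8,8a-hexahydroazulen-6(7H)-one, via ammonium iodide 33 (not isolated)
Conditions: MeI, Et2O/CH2Cl2, rt; then DBU, CH2Cl2, rt
Reagents that add atoms: none
Why: Quaternisation and Hofmann-type β-elimination (Eschenmoser methylenation) give the α-methylene ketone, which cannot isomerise into the ring because C4 is quaternary.

**Fragment union (steps 27–28)**

Step 27
Reactants: 15 the iodide; 34 the α-methylene ketone
Product: 35 (3aR,5R,8aR)-5-{2-[(3R,5aR,6R,7S,9aR)-3,7-dihydroxy-2,2,5a,7-tetramethyldecahydro-1-benzoxepin-6-yl]ethyl}-1,4,4-trimethyl-3,3a,4,5,8,8a-hexahydroazulen-6(7H)-one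
Conditions: (Me3Si)3SiH, AIBN, toluene, 80 °C (slow addition of silane)
Reagents that add atoms: none
Why: Giese addition of the primary alkyl radical to the exocyclic enone tolerates the free hydroxyls; the α-keto radical at C5 should take hydrogen from the convex face (the face of H-3a/H-8a), placing the side chain cis to the five-membered ring.

Step 28
Reactants: 35 the keto diol
Product: 36 target, (3R,5aR,6R,7S,9aR)-6-{2-[(3aR,5R,6S,8aR)-6-hydroxy-1,4,4,6-tetramethyl-3,3a,4,5,6,7,8,8a-octahydroazulen-5-yl]ethyl}-2,2,5a,7-tetramethyldecahydro-1-benzoxepine-3,7-diol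
Conditions: MeLi, CeCl3 (excess), THF, −78 °C
Reagents that add atoms: methyllithium, [Li]C
Why: Organocerium 1,2-addition (suppresses enolisation of the hindered ketone); attack on the convex face, anti to the C5 side chain, should give the tertiary alcohol with OH cis to the side chain.

## Compound list

1 | nerol, (2Z)-3,7-dimethylocta-2,6-dien-1-ol | CC(C)=CCC/C(C)=C\CO | starting material
2 | (2R,3S)-2,3-epoxynerol | OC[C@H]1O[C@@]1(C)CCC=C(C)C | intermediate
3 | (2S,3S)-3,7-dimethyl-2-(prop-1-en-2-yl)oct-6-ene-1,3-diol | OC[C@@H]([C@@](C)(O)CCC=C(C)C)C(C)=C | intermediate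
4 | (4S,5S)-2,2-di-tert-butyl-4-methyl-4-(4-methylpent-3-en-1-yl)-5-(prop-1-en-2-yl)-1,3,2-dioxasilinane | CC(C)(C)[Si]1(C(C)(C)C)OC[C@@H]([C@@](C)(O1)CCC=C(C)C)C(C)=C | intermediate
5 | side-chain epoxide of 4 (oxirane CH epimers) | CC(C)(C)[Si]1(C(C)(C)C)OC[C@@H]([C@@](C)(O1)CCC2OC2(C)C)C(C)=C | intermediate (not isolated)
6 | 3-[(4S,5S)-2,2-di-tert-butyl-4-methyl-5-(prop-1-en-2-yl)-1,3,2-dioxasilinan-4-yl]propanal | CC(C)(C)[Si]1(C(C)(C)C)OC[C@@H]([C@@](C)(O1)CCC=O)C(C)=C | intermediate
7 | 7-[(4S,5S)-dioxasilinan-4-yl]-2-methylhept-3-yne-2,5-diol (C5 epimers) | CC(C)(C)[Si]1(C(C)(C)C)OC[C@@H]([C@@](C)(O1)CCC(O)C#CC(C)(C)O)C(C)=C | intermediate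
8 | 1-[(4S,5S)-dioxasilinan-4-yl]-6-hydroxy-6-methylhept-4-yn-3-one | CC(C)(C)[Si]1(C(C)(C)C)OC[C@@H]([C@@](C)(O1)CCC(=O)C#CC(C)(C)O)C(C)=C | intermediate
9 | 5-(diethylamino)-1-[(4S,5S)-dioxasilinan-4-yl]-6-hydroxy-6-methylhept-4-en-3-one | CC(C)(C)[Si]1(C(C)(C)C)OC[C@@H]([C@@](C)(O1)CCC(=O)C=C(N(CC)CC)C(C)(C)O)C(C)=C | intermediate (not isolated)
10 | 5-{2-[(4S,5S)-2,2-di-tert-butyl-4-methyl-5-(prop-1-en-2-yl)-1,3,2-dioxasilinan-4-yl]ethyl}-2,2-dimethylfuran-3(2H)-one | CC(C)(C)[Si]1(C(C)(C)C)OC[C@@H]([C@@](C)(O1)CCC2=CC(=O)C(C)(C)O2)C(C)=C | intermediate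
11 | cyclobutane photoadduct (oxolanone/cyclobutane/cyclohexane/dioxasilinane; cis fusions; quaternary methyl anti to H-6) | CC(C)(C)[Si]1(C(C)(C)C)OC[C@@H]2[C@@]3(C)C[C@@H]4C(=O)C(C)(C)O[C@]34CC[C@]2(C)O1 | intermediate
12 | silylene acetal of (5aR,6S,7S,9aR)-7-hydroxy-6-(hydroxymethyl)-2,2,5a,7-tetramethyloctahydro-1-benzoxepin-3(2H)-one | CC(C)(C)[Si]1(C(C)(C)C)OC[C@@H]2[C@@]3(C)CCC(=O)C(C)(C)O[C@@H]3CC[C@]2(C)O1 | intermediate
13 | silylene acetal of (3R,5aR,6S,7S,9aR)-6-(hydroxymethyl)-2,2,5a,7-tetramethyldecahydro-1-benzoxepine-3,7-diol | CC(C)(C)[Si]1(C(C)(C)C)OC[C@@H]2[C@@]3(C)CC[C@@H](O)C(C)(C)O[C@@H]3CC[C@]2(C)O1 | intermediate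
14 | (3R,5aR,6S,7S,9aR)-6-(hydroxymethyl)-2,2,5a,7-tetramethyldecahydro-1-benzoxepine-3,7-diol | OC[C@@H]1[C@@]2(C)CC[C@@H](O)C(C)(C)O[C@@H]2CC[C@]1(C)O | intermediate
15 | (3R,5aR,6R,7S,9aR)-6-(iodomethyl)-2,2,5a,7-tetramethyldecahydro-1-benzoxepine-3,7-diol | IC[C@@H]1[C@@]2(C)CC[C@@H](O)C(C)(C)O[C@@H]2CC[C@]1(C)O | intermediate
16 | (S)-(+)-carvone | CC1=CC[C@@H](CC1=O)C(C)=C | starting material
17 | (1S,5S)-cis-carveol | CC1=CC[C@@H](C[C@@H]1O)C(C)=C | intermediate
18 | (1S,2S,4R,6R)-1-methyl-4-(prop-1-en-2-yl)-7-oxabicyclo[4.1.0]heptan-2-ol (epoxide syn to OH) | C[C@@]12O[C@@H]1C[C@@H](C[C@@H]2O)C(C)=C | intermediate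
19 | tert-butyldimethylsilyl ether of 18 | C[C@@]12O[C@@H]1C[C@@H](C[C@@H]2O[Si](C)(C)C(C)(C)C)C(C)=C | intermediate
20 | (3R,5S)-5-[(tert-butyldimethylsilyl)oxy]-6-oxo-3-(prop-1-en-2-yl)heptanal | CC(=O)[C@@H](O[Si](C)(C)C(C)(C)C)C[C@H](CC=O)C(C)=C | intermediate
21 | (3S,5S)-3-[(tert-butyldimethylsilyl)oxy]-2-methyl-5-(prop-1-en-2-yl)cyclopent-1-ene-1-carbaldehyde | O=CC1=C(C)[C@@H](O[Si](C)(C)C(C)(C)C)C[C@H]1C(C)=C | intermediate
22 | primary allylic alcohol from 21 | OCC1=C(C)[C@@H](O[Si](C)(C)C(C)(C)C)C[C@H]1C(C)=C | intermediate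
23 | primary allylic bromide from 22 | BrCC1=C(C)[C@@H](O[Si](C)(C)C(C)(C)C)C[C@H]1C(C)=C | intermediate
24 | silyloxy Weinreb amide | CON(C)C(=O)CCC1=C(C)[C@@H](O[Si](C)(C)C(C)(C)C)C[C@H]1C(C)=C | intermediate
25 | hydroxy Weinreb amide (OH cis to isopropenyl) | CON(C)C(=O)CCC1=C(C)[C@@H](O)C[C@H]1C(C)=C | intermediate
26 | N-allyl-N-(2-nitrobenzenesulfonyl)hydrazine (inverted carbinol carbon) | CON(C)C(=O)CCC1=C(C)[C@H](N(N)S(=O)(=O)c2ccccc2[N+](=O)[O-])C[C@H]1C(C)=C | intermediate (not isolated)
27 | allylic monoalkyl diazene | CON(C)C(=O)CCC1=C(C)[C@H](N=N)C[C@H]1C(C)=C | intermediate (not isolated)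
28 | N-methoxy-N-methyl-3-[(1R,5R)-2-methyl-5-(prop-1-en-2-yl)cyclopent-2-en-1-yl]propanamide | CON(C)C(=O)CC[C@H]1C(C)=CC[C@H]1C(C)=C | intermediate
29 | 5-[(1R,5R)-2-methyl-5-(prop-1-en-2-yl)cyclopent-2-en-1-yl]pent-1-en-3-one | C=CC(=O)CC[C@H]1C(C)=CC[C@H]1C(C)=C | intermediate
30 | (3aR,8aR)-1,4-dimethyl-3,3a,8,8a-tetrahydroazulen-6(7H)-one | O=C1C=C(C)[C@@H]2CC=C(C)[C@@H]2CC1 | intermediate
31 | trimethylsilyl enol ether (C5=C6) of the 4,4-dimethyl ketone | C[Si](C)(C)OC1=CC(C)(C)[C@@H]2CC=C(C)[C@@H]2CC1 | intermediate (not isolated)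
32 | (3aR,8aR)-5-[(dimethylamino)methyl]-1,4,4-trimethyl-3,3a,4,5,8,8a-hexahydroazulen-6(7H)-one (C5 epimers) | O=C1C(CN(C)C)C(C)(C)[C@@H]2CC=C(C)[C@@H]2CC1 | intermediate
33 | trimethylammonium iodide of 32 | O=C1C(C[N+](C)(C)C)C(C)(C)[C@@H]2CC=C(C)[C@@H]2CC1.[I-] | intermediate (not isolated)
34 | (3aR,8aR)-1,4,4-trimethyl-5-methylidene-3,3a,4,5,8,8a-hexahydroazulen-6(7H)-one | O=C1C(=C)C(C)(C)[C@@H]2CC=C(C)[C@@H]2CC1 | intermediate
35 | coupled keto diol | CC1=CC[C@@H]2[C@H]1CCC(=O)[C@H](CC[C@@H]1[C@@]3(C)CC[C@@H](O)C(C)(C)O[C@@H]3CC[C@]1(C)O)C2(C)C | intermediate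
36 | target CNP0214586.1 | CC1=CC[C@@H]2[C@H]1CC[C@](C)(O)[C@H](CC[C@@H]1[C@@]3(C)CC[C@@H](O)C(C)(C)O[C@@H]3CC[C@]1(C)O)C2(C)C | target

## Step count and risks

Total steps: 28 (12 east, 14 west, 2 after union).
Longest linear sequence: 16 steps (steps 13–28, from (S)-carvone).

Steps most likely to fail:

**Step 8 (photocycloaddition).** The triplet 1,4-biradical may revert or close in the crossed sense, or the two faces of the isopropenyl group may be poorly differentiated, eroding the configuration of C5a. Fallback: a classical de Mayo sequence that sets out from aldehyde 6 and returns at oxepanone 12. Aldol addition of the lithium enolate of 3-methyl-3-(triethylsilyloxy)butan-2-one to 6 should give the β-hydroxy ketone F1, and Dess–Martin oxidation the β-diketone F2, which exists as its hydrogen-bonded enol. Irradiation through Pyrex should give the cyclobutanol F3, which undergoes retro-aldol cleavage in the flask to the 2,2-disubstituted cyclohexanone F4. Reductive etherification (Et3SiH, Me3SiOTf, CH2Cl2, −78 °C) should then engage the silyl ether oxygen with the ring ketone and reduce the seven-membered oxocarbenium ion by axial hydride delivery, giving 12. This fallback keeps photochemical C–C bond formation but with a different chromophore, a spontaneous fragmentation and a late C–O closure; it does not correct poor facial selectivity at C5a.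

**Step 9 (cyclobutane fragmentation).** Hydrogen delivery to the C9a radical may be unselective (cis-fused oxepane), or the α-alkoxy ketone may suffer reductive C–O cleavage or over-reduction. Fallback: heterolytic opening, setting out from 11 and returning at 12. Me3SiOTf should ionise the donor–acceptor cyclobutane (alkoxy-substituted C9a, acyl-substituted C4) to an oxocarbenium ion and a silyl enol ether, and Et3SiH present in the flask should reduce the oxocarbenium ion axially, anti to the C5a methyl; aqueous work-up gives 12. No compound outside the list is formed (F0).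

**Step 22 (reductive transposition).** The Mitsunobu displacement at the hindered cyclopentenol may be slow or proceed SN2′, so that hydrogen is delivered to the wrong carbon or face. Fallback: palladium-catalysed formate hydrogenolysis, setting out from 25 and returning at 28. Methyl chloroformate and pyridine should give the methyl carbonate F5; Pd(OAc)2, PBu3, HCO2H and Et3N in THF should then give the π-allylpalladium formate, whose hydride is delivered to the more substituted allyl terminus anti to the leaving group, i.e. on the face opposite the isopropenyl group, giving 28.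

## Further compounds

F1 | step 8 | β-hydroxy ketone from 6 and 3-methyl-3-(triethylsilyloxy)butan-2-one (carbinol epimers) | CC(C)(C)[Si]1(C(C)(C)C)OC[C@@H]([C@@](C)(O1)CCC(O)CC(=O)C(C)(C)O[Si](CC)(CC)CC)C(C)=C
F2 | step 8 | β-diketone (drawn as diketo form) | CC(C)(C)[Si]1(C(C)(C)C)OC[C@@H]([C@@](C)(O1)CCC(=O)CC(=O)C(C)(C)O[Si](CC)(CC)CC)C(C)=C
F3 | step 8 | de Mayo cyclobutanol photoadduct (acyl-bearing carbon unassigned) | CC(C)(C)[Si]1(C(C)(C)C)OC[C@@H]2[C@@]3(C)CC(C(=O)C(C)(C)O[Si](CC)(CC)CC)[C@@]3(O)CC[C@]2(C)O1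
F4 | step 8 | 1,5-diketone (2-methyl-2-(3-oxoalkyl)cyclohexanone) after retro-aldol | CC(C)(C)[Si]1(C(C)(C)C)OC[C@@H]2[C@@](C)(CCC(=O)C(C)(C)O[Si](CC)(CC)CC)C(=O)CC[C@]2(C)O1
F0 | step 9 | none | none
F5 | step 22 | methyl carbonate of 25 | CON(C)C(=O)CCC1=C(C)[C@@H](OC(=O)OC)C[C@H]1C(C)=C
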